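The data stem from a simulated flask with made-up constants; scatter was added.

Set side by side in percent, the flasks look far apart: after 1.50 min the beta run holds twice the percentage of isomer of the product that the alpha run holds after 80.0 s. Its charge, however, is smaller, and in concentration the two readings stand at 3.74 mM and 2.86 mM.

| flask | substrate | remark | time |
|---|---|---|---|
| alpha | 26 mM | the very flask that is asked about, followed so far |  |
| beta | 17 mM | run made earlier |  |
| flask | 26 mM |  | 2.5 min |

alpha run (percent of the substrate charged)

| time / s | target / % | isomer of the product / % |
|---|---|---|
| 10.0 | 38 | 2 |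
| 25.0 | 65 | 3 |
| 50.0 | 71 | 7 |
| 80.0 | 72 | 11 |

beta run (percent of the substrate charged)

| time / min | target / % | isomer of the product / % |
|---|---|---|
| 0.333 | 60 | 8 |
| 0.833 | 70 | 10 |
| 1.50 | 70 | 22 |
| 2.50 | 55 | 28 |

(each reading ± 2 percentage points)

- share of target in target plus isomer of the product at 0.25 s
- share of target in target plus isomer of the product at 6.0 s
- share of target in target plus isomer of the product at 2.5 min

- the numbers in the tables scatter by 2 percentage points (one standard deviation)
- a reading or a percentage of target counts all its forms, free or not

Dividing c(isomer) at the last reading of each run by the time since the start gives a pace: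

alpha: 11% of 26 mM in 80.0 s = 2.15 mM min⁻¹

beta: 28% of 17 mM in 2.50 min = 1.90 mM min⁻¹

Their mean, 2.02 mM min⁻¹, is the drain w: the concentration of isomer of the product gained per minute. Beta's pace applied to alpha gives 9.74% against the 11% read, with a scatter of 2 percentage points. A gain that keeps its pace across both charges is called zero-order, and in percent it is w·t divided by the charge.

Now the question turned round: what would put isomer of the product level with target in this flask at 2.5 min? Target plus isomer reads 83.0% at the end of alpha and 83.0% at the end of beta. If that sum holds, isomer must reach half of it, which takes a drain of 4.32 mM min⁻¹, twice the one read. The drain as read gives instead: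

isomer = w·t/c(substrate charged) = 19.5%

share = 76.5%

The forecast, at 96%, 95% and 74%, reads the last from a time lag, “Alpha runs about 30–40 s behind beta in this decline”, and stands 2.5 points below this reckoning.

The flask gives 96.4%, 93.0% and 74.9%.

    crystals ⇌ target, rate k1*(cs1 - [target]) while solid is left; crystals form when [target] > cs1 (solubility = 0.300 mM, k = 4.60 s⁻¹)
    substrate ⇌ isomer of the product (K = 90.0, k = 0.00140 s⁻¹)
    substrate ⇌ target (K = 0.670, k = 0.0600 s⁻¹)
    target ⇌ isomer of the product (k = 0.110 s⁻¹)
    2 substrate → homo dimer (k = 0.360 L mol⁻¹ s⁻¹)

At 2.50 min this flask holds 21.3% isomer of the product where w gave 19.5%, and crystals carry 62.6% of the charge. In the neighbour charged with 10 mM, the same drain gives 50.5% isomer of the product, and that neighbour holds 49.9%, with the share of target down at 44.3%.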